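**Retrosynthetic overview**
- Agastenol is opened at the benzylic C2–O bond of the oxolane, the only ring made in the route and formed in the last step. The precursor is an acyclic (E,E)-diene alcohol that already carries the 4-hydroxybenzoate; ring closure is a catalytic asymmetric protonation/C–O closure that sets C3 and C2 together.
- The mono-ester comes from a C2-symmetric 2,3-bis(vanillylidene)butane-1,4-diol and 4-hydroxybenzoic acid by chemoselective mono-Mitsunobu esterification. The ester also blocks the second CH2OH, so only one ring can close.
- The diol comes from a dimethyl (E,E)-bis(arylidene)succinate by DIBAL-H reduction and O-deallylation.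
- The diester comes from two O-allylvanillin units and dimethyl succinate by double Stobbe condensation, which fixes the E geometry of the benzylidene found in the target.

Assumption: O-allylvanillin is bought (otherwise one step from vanillin and allyl bromide), and the catalyst in step 5 is used as whichever antipode delivers 3S, chosen by trial.

**Step 1**
Reactants: 1 4-(allyloxy)-3-methoxybenzaldehyde (2.1 equiv); 2 dimethyl succinate
Product: 4 dimethyl (2E,3E)-2,3-bis[(4-allyloxy-3-methoxyphenyl)methylidene]butanedioate, via Stobbe diacid 3 (not isolated)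
Conditions: NaOMe (3 equiv), MeOH, reflux, 16 h; then conc. H2SO4 (excess), MeOH, reflux, 12 h
Reagents that add atoms: methanol, CO
Why: Double Stobbe condensation (aldol, γ-lactonisation and E1cB ring opening, twice) gives the E,E-fulgenic acid with each aryl trans to its carboxyl, and Fischer esterification in the same methanol returns the crystalline diester.

**Step 2**
Reactants: 4 dimethyl (2E,3E)-2,3-bis[(4-allyloxy-3-methoxyphenyl)methylidene]butanedioate
Product: 5 (2E,3E)-2,3-bis[(4-allyloxy-3-methoxyphenyl)methylidene]butane-1,4-diol
Conditions: DIBAL-H (5 equiv), CH2Cl2, −78 to 0 °C; aq. Rochelle salt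
Reagents that add atoms: none
Why: DIBAL-H 1,2-reduction of enoates gives the allylic alcohols without conjugate reduction, so both alkene geometries and the allyl ethers are untouched.

**Step 3**
Reactants: 5 (2E,3E)-2,3-bis[(4-allyloxy-3-methoxyphenyl)methylidene]butane-1,4-diol
Product: 6 (2E,3E)-2,3-bis[(4-hydroxy-3-methoxyphenyl)methylidene]butane-1,4-diol
Conditions: Pd(PPh3)4 (5 mol%), morpholine (6 equiv), degassed THF, rt; pH 6 buffer work-up
Reagents that add atoms: none
Why: Tsuji–Trost deallylation ionises only the aryl allyl ethers (phenoxide leaving group) and morpholine traps the π-allyl, while the free allylic alcohols are not ionised by Pd(0).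

**Step 4**
Reactants: 6 (2E,3E)-2,3-bis[(4-hydroxy-3-methoxyphenyl)methylidene]butane-1,4-diol (2.0 equiv, excess recovered); 7 4-hydroxybenzoic acid (1.0 equiv)
Product: 8 [(2E,3E)-4-hydroxy-2,3-bis[(4-hydroxy-3-methoxyphenyl)methylidene]butyl] 4-hydroxybenzoate
Conditions: PPh3 (1.2 equiv), DIAD (1.2 equiv, added last, dropwise), THF, 0 °C to rt
Reagents that add atoms: none
Why: Mitsunobu esterification pairs the primary alkoxyphosphonium with the carboxylate (pKa about 4.5) and leaves the phenols (pKa about 10) alone, and the excess of the symmetric diol biases the outcome toward the mono-ester.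

**Step 5**
Reactants: 8 [(2E,3E)-4-hydroxy-2,3-bis[(4-hydroxy-3-methoxyphenyl)methylidene]butyl] 4-hydroxybenzoate
Product: 9 agastenol = [(2R,3S,4E)-2-(4-hydroxy-3-methoxyphenyl)-4-[(4-hydroxy-3-methoxyphenyl)methylidene]oxolan-3-yl]methyl 4-hydroxybenzoate
Conditions: 3,3'-bis(2,4,6-triisopropylphenyl)-BINOL N-triflylphosphoramide (5 mol%; the antipode that gives the 3S product), dry CH2Cl2 (0.02 M), −30 °C, 24 h; Et3N quench at −30 °C
Reagents that add atoms: none
Why: Proposed new method: catalytic asymmetric protonative cycloisomerisation (a formal 5-endo hydroalkoxylation), in which the 4-hydroxystyrene of the ester-bearing arm acts as a vinylogous enol, so the chiral acid, hydrogen-bonded through P=O to the free CH2OH, protonates the future C3 on one face to give an ion-paired p-quinone-methide-like benzylic cation that is closed at once by 5-exo-trig attack of that OH on the methide carbon (new C2–O bond) with the aryl trans to the CH2O-ester arm; C3 (S) is thus set by catalyst-controlled C-protonation and C2 (R) by substrate-controlled closure; the two inward-pointing aryls twist the diene so each arm behaves as an isolated styrene, and the benzoate blocks the only other hydroxyl; the closest known reaction types are chiral Brønsted-acid-catalysed intramolecular hydroalkoxylation of alkenes, chiral-phosphoric-acid 1,6-additions to in situ p-quinone methides and enantioselective protonation of enol derivatives, none of which has set a stereocentre by C-protonation of a trisubstituted hydroxystyrene within a 1,3-diene.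

**Compound list**
1 | 4-(allyloxy)-3-methoxybenzaldehyde (O-allylvanillin) | C=CCOc1ccc(C=O)cc1OC | starting material
2 | dimethyl succinate | COC(=O)CCC(=O)OC | starting material
3 | (2E,3E)-2,3-bis[(4-allyloxy-3-methoxyphenyl)methylidene]butanedioic acid (Stobbe diacid) | OC(=O)/C(=C/c1ccc(OCC=C)c(OC)c1)/C(=C\c1ccc(OCC=C)c(OC)c1)C(=O)O | intermediate (not isolated)
4 | dimethyl (2E,3E)-2,3-bis[(4-allyloxy-3-methoxyphenyl)methylidene]butanedioate | COC(=O)/C(=C/c1ccc(OCC=C)c(OC)c1)/C(=C\c1ccc(OCC=C)c(OC)c1)C(=O)OC | intermediate
5 | (2E,3E)-2,3-bis[(4-allyloxy-3-methoxyphenyl)methylidene]butane-1,4-diol | OC/C(=C/c1ccc(OCC=C)c(OC)c1)/C(=C\c1ccc(OCC=C)c(OC)c1)CO | intermediate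
6 | (2E,3E)-2,3-bis[(4-hydroxy-3-methoxyphenyl)methylidene]butane-1,4-diol | OC/C(=C/c1ccc(O)c(OC)c1)/C(=C\c1ccc(O)c(OC)c1)CO | intermediate
7 | 4-hydroxybenzoic acid | OC(=O)c1ccc(O)cc1 | starting material
8 | [(2E,3E)-4-hydroxy-2,3-bis[(4-hydroxy-3-methoxyphenyl)methylidene]butyl] 4-hydroxybenzoate | O=C(OC/C(=C/c1ccc(O)c(OC)c1)/C(=C\c1ccc(O)c(OC)c1)CO)c1ccc(O)cc1 | intermediate
9 | agastenol, (2R,3S,4E), aryl and CH2O-ester trans on the oxolane | COc1cc(/C=C2/CO[C@@H](c3ccc(O)c(OC)c3)[C@@H]2COC(=O)c2ccc(O)cc2)ccc1O | target

**Totals**
Total steps: 5. Longest linear sequence: 5 (1 and 2 to 9).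

**Three steps most likely to fail**

Step 5 (the proposed new step). Risks are modest facial selectivity in the C-protonation and unproductive protonation of the other arm, which would cause E/Z drift. Further risks are 1,4-addition to a 2,5-dihydrofuran isomer, Friedel–Crafts closure to an aryldihydronaphthalene, and acid re-opening of the product. The fallback uses known chemistry and sets out from 8. Ordinary Brønsted-acid Markovnikov hydroalkoxylation of the electron-rich styrene (p-TsOH·H2O, 5 mol%, CH2Cl2, 0 °C) gives the racemic 2,3-trans product, that is 9 together with its mirror image ent-agastenol F1. Preparative chiral SFC on an amylose carbamate phase then separates the two, and the route is rejoined at 9.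

Step 4. Risks are the mono/di-ester statistics, Mitsunobu cyclodehydration of the 1,4-diol to a 3,4-bis(arylidene)oxolane, and stray O-alkylation of phenols. The fallback reverses the order of the last two operations and sets out from 6. Diol 6 is cyclised under the step 5 catalyst (whichever antipode delivers 3S), stopped at partial conversion so that the second hydroxyl does not close a furofuran, to give the hydroxymethyl oxolane [(2R,3S,4E)-2-(4-hydroxy-3-methoxyphenyl)-4-[(4-hydroxy-3-methoxyphenyl)methylidene]oxolan-3-yl]methanol F2. Its single, non-allylic primary alcohol is then esterified with 7 under Mitsunobu conditions, with no mono-selection needed, and the route is rejoined at 9. This fallback still depends on the unproven step 5 chemistry; if that also fails, the racemic acid cyclisation and resolution described for step 5 would be applied here.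

Step 1. Risks are a sluggish second condensation on the half-ester carboxylate and E/Z mixtures. The fallback builds the diene stepwise and sets out from 1 and 2. A single Stobbe condensation (1 equiv of 1, NaOMe, MeOH) gives the half-ester (3E)-4-(4-allyloxy-3-methoxyphenyl)-3-(methoxycarbonyl)but-3-enoic acid F3. Fischer esterification gives dimethyl (2E)-2-[(4-allyloxy-3-methoxyphenyl)methylidene]butanedioate F4. Its lithium enolate (LDA, THF, −78 °C) is condensed with a second equivalent of 1 (aldol, lactonisation, elimination) to give (2E,3E)-2,3-bis[(4-allyloxy-3-methoxyphenyl)methylidene]butanedioic acid monomethyl ester F5. Esterification with MeOH/H2SO4 rejoins the route at 4.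

**Further compounds**
F1 | step 5 | ent-agastenol, (2S,3R,4E) | COc1cc(/C=C2/CO[C@H](c3ccc(O)c(OC)c3)[C@H]2COC(=O)c2ccc(O)cc2)ccc1O
F2 | step 4 | [(2R,3S,4E)-2-(4-hydroxy-3-methoxyphenyl)-4-[(4-hydroxy-3-methoxyphenyl)methylidene]oxolan-3-yl]methanol | COc1cc(/C=C2/CO[C@@H](c3ccc(O)c(OC)c3)[C@@H]2CO)ccc1O
F3 | step 1 | (3E)-4-(4-allyloxy-3-methoxyphenyl)-3-(methoxycarbonyl)but-3-enoic acid | OC(=O)C/C(=C\c1ccc(OCC=C)c(OC)c1)C(=O)OC
F4 | step 1 | dimethyl (2E)-2-[(4-allyloxy-3-methoxyphenyl)methylidene]butanedioate | COC(=O)C/C(=C\c1ccc(OCC=C)c(OC)c1)C(=O)OC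
F5 | step 1 | (2E,3E)-2,3-bis[(4-allyloxy-3-methoxyphenyl)methylidene]butanedioic acid monomethyl ester | COC(=O)/C(=C/c1ccc(OCC=C)c(OC)c1)/C(=C\c1ccc(OCC=C)c(OC)c1)C(=O)O
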